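**Retrosynthetic overview**
1. Ring A of arzanol (the benzene ring, C1'–C6') carries oxygen on C2', C4' and C6', and carbon on C1' (CH2 bridge), C3' (prenyl) and C5' (acetyl). This is the pattern of a folded tetraketide, so opening ring bond C4'–C5' (retro-Claisen) gives methyl 3,5,7-trioxooctanoate with prenyl on chain C2 and the pyronylmethyl group on chain C4.
2. The chain C4–CH2 bond is cut next (retro-Michael). The pieces are the 3-methylidene form of the pyrone (pyrone plus Eschenmoser's salt) and a 3,5-dioxo ester whose C7 ketone is held as a dioxolane, which leaves C4 as its only carbon between two ketones.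
3. The dioxo ester is cut at C4–C5 into the dianion of methyl 2-prenylacetoacetate and the Weinreb amide of (2-methyl-1,3-dioxolan-2-yl)acetic acid.
4. Ring order: pyrone ring B is made first (silyl enol ether of 3-pentanone plus malonyl dichloride, step 2) and benzene ring A last (step 8).

Key step: step 8

Remark: chain numbers C1–C8 follow the octanoate of the cyclization precursor throughout (the dioxolane carbon is C7). The open-chain β-dicarbonyl intermediates are racemic, epimerizable at C2 and C4, and mixtures of keto, enol and (once the pyrone is attached) hemiketal tautomers, and they are drawn as keto forms. Both centres end as sp2 ring carbons, arzanol has no stereocentre and its alkene has no E/Z isomers, so no stereocontrol is needed.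

Step 1
Reactants: 1 3-pentanone
Product: 2 3-(trimethylsilyloxy)pent-2-ene (E/Z mixture)
Conditions: TMSOTf, Et3N, CH2Cl2, 0 °C
Reagents that add atoms: trimethylsilyl trifluoromethanesulfonate, C[Si](C)(C)OS(=O)(=O)C(F)(F)F
Why: Soft enolization and O-silylation (silyl enol ether formation) of a symmetrical ketone raises no regiochemical question, and both alkene isomers lead to the same pyrone.

Step 2
Reactants: 2 3-(trimethylsilyloxy)pent-2-ene; 3 malonyl dichloride
Product: 5 6-ethyl-4-hydroxy-5-methyl-2H-pyran-2-one, via 4-methyl-3,5-dioxoheptanoyl chloride 4 (not isolated)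
Conditions: Et2O, −78 °C to rt
Reagents that add atoms: none
Why: This is the known 4-hydroxy-2-pyrone synthesis by double acylation of a silyl enol ether with malonyl dichloride, in which C-acylation at the methyl-bearing enol carbon with loss of the silyl group gives 4, whose C5 enol oxygen then closes on the remaining acid chloride (6-exo-trig lactonization), placing methyl on C5 and ethyl on C6 of ring B.

Step 3
Reactants: 6 methyl acetoacetate; 7 prenyl bromide (1-bromo-3-methylbut-2-ene)
Product: 8 methyl 2-acetyl-5-methylhex-4-enoate (methyl 2-prenylacetoacetate, racemic)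
Conditions: K2CO3, acetone, reflux
Reagents that add atoms: none
Why: In this acetoacetic ester alkylation the soft enolate displaces the primary allylic bromide by SN2 at the unsubstituted terminus, a slight excess of 6 holds back dialkylation, and the new C2 centre is racemic and is erased in step 8.

Step 4
Reactants: 9 ethyl (2-methyl-1,3-dioxolan-2-yl)acetate
Product: 10 N-methoxy-N-methyl-2-(2-methyl-1,3-dioxolan-2-yl)acetamide
Conditions: MeNH(OMe)·HCl, iPrMgCl, THF, −20 to 0 °C
Reagents that add atoms: N,O-dimethylhydroxylamine hydrochloride, CNOC.Cl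
Why: Ester aminolysis by the magnesium amide of N,O-dimethylhydroxylamine (Weinreb amide formation) runs below 0 °C, where β-elimination of the dioxolane oxygen from the enolized ester should not compete.

Step 5
Reactants: 8 methyl 2-acetyl-5-methylhex-4-enoate; 10 N-methoxy-N-methyl-2-(2-methyl-1,3-dioxolan-2-yl)acetamide
Product: 12 methyl 6-(2-methyl-1,3-dioxolan-2-yl)-2-(3-methylbut-2-en-1-yl)-3,5-dioxohexanoate (racemic), via dilithium dianion 11 (not isolated)
Conditions: LiN(iPr)2 (2.2 equiv per 8), THF, −78 to 0 °C; then 10 (0.8 equiv), −78 to −20 °C; aq NH4Cl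
Reagents that add atoms: none
Why: In this γ-acylation of a β-keto ester dianion (Weinreb ketone synthesis) the more basic terminal CH2 carbanion of 11 attacks the amide, which releases the new C5 ketone only on quenching, so the acidic product does not consume 11 and no second addition occurs.

Step 6
Reactants: 5 6-ethyl-4-hydroxy-5-methyl-2H-pyran-2-one; 13 Eschenmoser's salt (dimethylmethylideneammonium iodide); 12 methyl 6-(2-methyl-1,3-dioxolan-2-yl)-2-(3-methylbut-2-en-1-yl)-3,5-dioxohexanoate
Product: 16 methyl 4-[(6-ethyl-4-hydroxy-5-methyl-2-oxo-2H-pyran-3-yl)methyl]-6-(2-methyl-1,3-dioxolan-2-yl)-2-(3-methylbut-2-en-1-yl)-3,5-dioxohexanoate (C2/C4 epimer mixture), via Mannich base hydroiodide 14 (not isolated), via 3-methylidenepyran-2,4-dione 15 (not isolated)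
Conditions: 5, 13 (1.0 equiv), MeCN, rt; then 12 (1.2 equiv), iPr2NEt, 40 °C; cold aq citric acid
Reagents that add atoms: none
Why: A Mannich reaction at C3, the only free nucleophilic carbon of 5, is followed by base-induced loss of dimethylamine to the quinone-methide-like acceptor 15 and by Michael addition of 12 through chain C4, its only carbon between two ketones (C2 is a hindered tertiary β-keto ester carbon and C6 is singly activated because C7 is ketalized), and the new C4 centre is uncontrolled, epimerizable and erased in step 8.

Step 7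
Reactants: 16 the ketal-protected Michael adduct
Product: 17 methyl 4-[(6-ethyl-4-hydroxy-5-methyl-2-oxo-2H-pyran-3-yl)methyl]-2-(3-methylbut-2-en-1-yl)-3,5,7-trioxooctanoate (C2/C4 epimer and tautomer mixture, used crude)
Conditions: 1 M aq HCl, THF, 0 °C to rt, short contact
Reagents that add atoms: water, O
Why: Acid-catalysed ketal hydrolysis with dilute acid at or below room temperature should free the C7 ketone while ester, prenyl alkene and pyrone persist, and the short contact is meant to hold back dehydrative closure of the pyrone 4-OH or of an enol oxygen onto a neighbouring ketone.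

Step 8
Reactants: 17 methyl 4-[(6-ethyl-4-hydroxy-5-methyl-2-oxo-2H-pyran-3-yl)methyl]-2-(3-methylbut-2-en-1-yl)-3,5,7-trioxooctanoate
Product: 19 arzanol, via cyclohexane-1,3,5-trione tautomer 18 (not isolated)
Conditions: Mg(OMe)2 (5 equiv), MeOH, Ar, 50 °C; then 1 M aq HCl, 0 °C
Reagents that add atoms: none
Why: Mg(OMe)2 ionizes the pyrone 4-OH and binds the C5/C7 diketone as a six-membered magnesium chelate whose central carbon C6 adds to the ester carbonyl C1; loss of methoxide from the tetrahedral adduct makes ring bond C4'–C5' and gives trione 18, which enolizes three times to the magnesium phenoxide of ring A, an irreversible sink that pulls the earlier equilibria forward. The closest known reaction type is the intramolecular Claisen (Dieckmann-type) cyclization of 3,5,7-trioxoalkanoates and of their 2-pyrone lactones to acylphloroglucinols under Mg(OMe)2 or alkali. The one ring closed, carbocycle A, forms in a 6-(enolexo)-exo-trig mode when the chelate is written as the C6=C7 enolate (6-(enolendo)-exo-trig for the C5=C6 form, likewise allowed). No stereocentre is created, and the epimeric centres C2 and C4 of 17 become the sp2 carbons C3' and C1'. The step needs Claisen closure to win over aldol, lactone and cleavage pathways: attack of C2 on C7 would make a quaternary prenyl-bearing carbon that cannot dehydrate to an arene and so reverts, attack of the unactivated C8 methyl on C3 is disfavoured by the two tertiary carbons flanking that ketone, the lactone from the C5 enol oxygen and C1 is reopened by methoxide, and enolate formation across C3–C5 and C5–C7 shields the ketones from retro-Claisen attack. Ring B persists as its 4-oxido anion, a poor electrophile without a doubly activated carbon nucleophile, so any methanolysis of it has no irreversible exit.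

**Compound list**
1 | 3-pentanone | CCC(=O)CC | starting material
2 | 3-(trimethylsilyloxy)pent-2-ene (E/Z mixture) | CC=C(CC)O[Si](C)(C)C | intermediate
3 | malonyl dichloride | O=C(Cl)CC(=O)Cl | starting material
4 | 4-methyl-3,5-dioxoheptanoyl chloride (not isolated) | CCC(=O)C(C)C(=O)CC(=O)Cl | intermediate
5 | 6-ethyl-4-hydroxy-5-methyl-2H-pyran-2-one | CCc1oc(=O)cc(O)c1C | intermediate
6 | methyl acetoacetate | COC(=O)CC(C)=O | starting material
7 | prenyl bromide (1-bromo-3-methylbut-2-ene) | CC(C)=CCBr | starting material
8 | methyl 2-acetyl-5-methylhex-4-enoate (racemic) | COC(=O)C(CC=C(C)C)C(C)=O | intermediate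
9 | ethyl (2-methyl-1,3-dioxolan-2-yl)acetate | CCOC(=O)CC1(C)OCCO1 | starting material
10 | N-methoxy-N-methyl-2-(2-methyl-1,3-dioxolan-2-yl)acetamide | CON(C)C(=O)CC1(C)OCCO1 | intermediate
11 | dilithium dianion (bis-enolate) of 8 (not isolated) | [Li+].[Li+].COC([O-])=C(CC=C(C)C)C([O-])=C | intermediate
12 | methyl 6-(2-methyl-1,3-dioxolan-2-yl)-2-(3-methylbut-2-en-1-yl)-3,5-dioxohexanoate (racemic) | COC(=O)C(CC=C(C)C)C(=O)CC(=O)CC1(C)OCCO1 | intermediate
13 | Eschenmoser's salt (dimethylmethylideneammonium iodide) | C[N+](C)=C.[I-] | starting material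
14 | 3-[(dimethylamino)methyl]-6-ethyl-4-hydroxy-5-methyl-2H-pyran-2-one hydroiodide (not isolated) | CCc1oc(=O)c(CN(C)C)c(O)c1C.I | intermediate
15 | 6-ethyl-5-methyl-3-methylidene-2H-pyran-2,4(3H)-dione (not isolated) | CCC1=C(C)C(=O)C(=C)C(=O)O1 | intermediate
16 | methyl 4-[(6-ethyl-4-hydroxy-5-methyl-2-oxo-2H-pyran-3-yl)methyl]-6-(2-methyl-1,3-dioxolan-2-yl)-2-(3-methylbut-2-en-1-yl)-3,5-dioxohexanoate (epimer mixture) | COC(=O)C(CC=C(C)C)C(=O)C(Cc1c(O)c(C)c(CC)oc1=O)C(=O)CC1(C)OCCO1 | intermediate
17 | methyl 4-[(6-ethyl-4-hydroxy-5-methyl-2-oxo-2H-pyran-3-yl)methyl]-2-(3-methylbut-2-en-1-yl)-3,5,7-trioxooctanoate (epimer mixture) | COC(=O)C(CC=C(C)C)C(=O)C(Cc1c(O)c(C)c(CC)oc1=O)C(=O)CC(C)=O | intermediate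
18 | 2-acetyl-4-[(6-ethyl-4-hydroxy-5-methyl-2-oxo-2H-pyran-3-yl)methyl]-6-(3-methylbut-2-en-1-yl)cyclohexane-1,3,5-trione (not isolated) | CC(=O)C1C(=O)C(CC=C(C)C)C(=O)C(Cc2c(O)c(C)c(CC)oc2=O)C1=O | intermediate
19 | arzanol | CCc1oc(=O)c(Cc2c(O)c(CC=C(C)C)c(O)c(C(C)=O)c2O)c(O)c1C | target

**Step count.** The route has 8 steps in total. The longest linear sequence is 5 steps (steps 3, 5, 6, 7, 8), and the branches through steps 1–2 and through step 4 are no longer.

**Steps most likely to fail**

1. Step 8.
   - Risk: ring closure may lose to base-induced retro-Michael release of the pyronylmethyl unit from chain C4. It may also lose to retro-Claisen cleavage of the crowded C3–C4–C5 diketone, or to sluggish attack on an ester flanked by a tertiary carbon.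
   - Fallback: the same Claisen closure is carried out before the bridge is installed. It sets out from 12.
   - Ketal hydrolysis (1 M aq HCl, THF) would give methyl 2-(3-methylbut-2-en-1-yl)-3,5,7-trioxooctanoate F1.
   - Mg(OMe)2 in MeOH would close this less hindered chain to 1-[2,4,6-trihydroxy-3-(3-methylbut-2-en-1-yl)phenyl]ethan-1-one F2.
   - F2 would then be alkylated at its one free ring carbon by acceptor 15, released with iPr2NEt from 14 (made from 5 and 13 as in step 6). This comes back to the route at 19.

2. Step 6.
   - Risk: the acceptor may be intercepted by free or regenerated pyrone (symmetrical methylene-bridged dimerization). The liberated dimethylamine may condense with the diketone, or the adduct may cyclodehydrate on warming.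
   - Fallback: the C4–CH2 link is built before the C4–C5 bond. It sets out from 5.
   - Michael addition to acrolein (cat. Et3N, MeCN) would give 7-ethyl-2-hydroxy-8-methyl-3,4-dihydro-2H,5H-pyrano[4,3-b]pyran-5-one F3.
   - Oxidation of the lactol (TEMPO, PhI(OAc)2, CH2Cl2) would give 7-ethyl-8-methyl-3,4-dihydro-2H,5H-pyrano[4,3-b]pyran-2,5-dione F4.
   - This enol lactone, an internal active ester, would be opened by two equivalents of the lithium enolate of methyl 5-methylhex-4-enoate (LiN(iPr)2, THF, −78 °C). The product is methyl 5-(6-ethyl-4-hydroxy-5-methyl-2-oxo-2H-pyran-3-yl)-2-(3-methylbut-2-en-1-yl)-3-oxopentanoate F5.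
   - Triple deprotonation of F5 with LiN(iPr)2 and γ-acylation at chain C4 by 10 comes back to the route at 16.
   - Competing lateral deprotonation of the 6-ethyl group is the reason this path is only the reserve.

3. Step 7.
   - Risk: acid may drive dehydrative ring closure of the pyrone 4-OH onto the C3 or C5 ketone, or of the freed triketone to a 4-pyranone, faster than the β-keto ketal hydrolyses.
   - Fallback: the pyrone hydroxyl is masked with a base-labile acyl group before the acid step. It sets out from 16.
   - Selective acylation of the most acidic OH (PivCl, Et3N, CH2Cl2, 0 °C) would give the pyrone 4-O-pivalate of 16 F6.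
   - Hydrolysis of its ketal (1 M aq HCl, THF) would give the pyrone 4-O-pivalate of 17 F7.
   - Under the conditions of step 8, methoxide would remove the pivalate first. This comes back to the route at 17, formed in the flask as its magnesium salt and cyclized on to 19.

**Further compounds**
F1 | step 8 | methyl 2-(3-methylbut-2-en-1-yl)-3,5,7-trioxooctanoate | COC(=O)C(CC=C(C)C)C(=O)CC(=O)CC(C)=O
F2 | step 8 | 1-[2,4,6-trihydroxy-3-(3-methylbut-2-en-1-yl)phenyl]ethan-1-one | CC(=O)c1c(O)cc(O)c(CC=C(C)C)c1O
F3 | step 6 | 7-ethyl-2-hydroxy-8-methyl-3,4-dihydro-2H,5H-pyrano[4,3-b]pyran-5-one (racemic lactol) | CCc1oc(=O)c2c(c1C)OC(O)CC2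
F4 | step 6 | 7-ethyl-8-methyl-3,4-dihydro-2H,5H-pyrano[4,3-b]pyran-2,5-dione | CCc1oc(=O)c2c(c1C)OC(=O)CC2
F5 | step 6 | methyl 5-(6-ethyl-4-hydroxy-5-methyl-2-oxo-2H-pyran-3-yl)-2-(3-methylbut-2-en-1-yl)-3-oxopentanoate (racemic) | COC(=O)C(CC=C(C)C)C(=O)CCc1c(O)c(C)c(CC)oc1=O
F6 | step 7 | methyl 4-{[4-(2,2-dimethylpropanoyloxy)-6-ethyl-5-methyl-2-oxo-2H-pyran-3-yl]methyl}-6-(2-methyl-1,3-dioxolan-2-yl)-2-(3-methylbut-2-en-1-yl)-3,5-dioxohexanoate (epimer mixture) | COC(=O)C(CC=C(C)C)C(=O)C(Cc1c(OC(=O)C(C)(C)C)c(C)c(CC)oc1=O)C(=O)CC1(C)OCCO1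
F7 | step 7 | methyl 4-{[4-(2,2-dimethylpropanoyloxy)-6-ethyl-5-methyl-2-oxo-2H-pyran-3-yl]methyl}-2-(3-methylbut-2-en-1-yl)-3,5,7-trioxooctanoate (epimer mixture) | COC(=O)C(CC=C(C)C)C(=O)C(Cc1c(OC(=O)C(C)(C)C)c(C)c(CC)oc1=O)C(=O)CC(C)=O
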